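**Retrosynthetic overview**

1. Flavone numbering is used throughout (oxepine CH2 = C9, O-bearing stereocentre = C10, carbinol carbon = C11). The route rests on one feature. Five of the seven oxepine atoms (2'-O, C10, C2, C1', C2') are the ring atoms of a 3-hydroxybenzofuran-2-carboxylate once C10 and C2 are joined. The other two, C9 and C3 with the C4 aroyl group on C3, are an aryl ethynyl ketone.
2. Endgame disconnections: 4'-O–Si; C6–alkenyl (Suzuki–Miyaura on a 6-iodide); both C11–CH3 bonds (MeMgBr on a C10 ester); C10–H (asymmetric hydrogenation of the C9=C10 α-aryloxyacrylic acid).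
3. Core disconnections: O1–C2 of the pyranone (acid cyclodehydration of a 1,3-diketone); then C9–C10 and C2–C3 of the oxepine (insertion of the ynone into the C2–C10 bond of the benzofuranone).
4. Fragments: the benzofuranone ester comes from methyl 2,4-dihydroxybenzoate (silylation, O-alkylation, Dieckmann). The ynone comes from 5-methoxyresorcinol (MOM protection, ortho-lithiation/formylation, ethynyl Grignard addition, oxidation).
5. Order of ring formation: furanone (temporary five-membered ring), then oxepine (by its expansion), then pyranone. Rings A and B come from the starting materials.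

Key step: step 8

Assumption: the spiro phosphine–oxazoline ligand (the diastereomer with like axial and central descriptors) is used for the hydrogenation as the enantiomer that delivers the drawn configuration. Which antipode sends hydrogen to the Si face of C10 in this cyclic acid has to be fixed by one test run with assignment of configuration, and both are equally available.

**Route**

Step 1
Reactants: 1 methyl 2,4-dihydroxybenzoate
Product: 2 methyl 2-hydroxy-4-(triisopropylsilyloxy)benzoate
Conditions: TIPSCl (1.05 equiv), imidazole, DMF, 0 °C → rt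
Reagents that add atoms: triisopropylsilyl chloride, CC(C)[Si](Cl)(C(C)C)C(C)C
Why: Chemoselective silyl ether formation: the 2-OH is tied up in a hydrogen bond to the ester carbonyl and is flanked by it, so the bulky chlorosilane should take only the free, more acidic 4-OH.

Step 2
Reactants: 2 methyl 2-hydroxy-4-(triisopropylsilyloxy)benzoate, 3 tert-butyl bromoacetate
Product: 4 methyl 2-(2-tert-butoxy-2-oxoethoxy)-4-(triisopropylsilyloxy)benzoate
Conditions: K2CO3 (anhydrous), acetone, reflux
Reagents that add atoms: none
Why: Williamson ether synthesis on the remaining phenol with a reactive α-bromo ester under anhydrous carbonate, which the hindered aryl TIPS ether tolerates; the tert-butyl ester is chosen so that the C10 carboxyl can later be freed by acid and never by hydroxide.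

Step 3
Reactants: 4 methyl 2-(2-tert-butoxy-2-oxoethoxy)-4-(triisopropylsilyloxy)benzoate
Product: 5 tert-butyl 3-hydroxy-6-(triisopropylsilyloxy)benzofuran-2-carboxylate
Conditions: KOtBu (1.5 equiv), THF, 0 °C; then cold 1 M HCl
Reagents that add atoms: none
Why: Dieckmann condensation: the aryloxyacetate enolate attacks the neighbouring methyl benzoate (5-exo-trig), methoxide leaves and the product is drawn out of the equilibrium as its aromatic enolate, while tert-butoxide matches the ester that stays and the TIPS ether tolerates the short cold exposure.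

Step 4
Reactants: 6 5-methoxyresorcinol
Product: 7 1-methoxy-3,5-bis(methoxymethoxy)benzene
Conditions: MOMCl (2.5 equiv), i-Pr2NEt, CH2Cl2, 0 °C → rt
Reagents that add atoms: chloromethyl methyl ether, COCCl
Why: Standard acetal protection of both phenols with the chloromethyl ether and a hindered amine base, which keeps ring A symmetric and installs two strong ortho-directing groups.

Step 5
Reactants: 7 1-methoxy-3,5-bis(methoxymethoxy)benzene
Product: 9 4-methoxy-2,6-bis(methoxymethoxy)benzaldehyde, via aryllithium 8 (not isolated)
Conditions: n-BuLi (1.1 equiv), TMEDA, THF, 0 °C; DMF, 0 °C → rt; H2O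
Reagents that add atoms: N,N-dimethylformamide, CN(C)C=O
Why: Directed ortho-metalation followed by formylation: the C–H flanked by the two chelating OMOM groups is the most acidic and best coordinated site, so lithiation there should prevail over the two OMe/OMOM-flanked positions, and DMF traps the aryllithium as the aldehyde.

Step 6
Reactants: 9 4-methoxy-2,6-bis(methoxymethoxy)benzaldehyde, 10 ethynylmagnesium bromide
Product: 11 (±)-1-[4-methoxy-2,6-bis(methoxymethoxy)phenyl]prop-2-yn-1-ol
Conditions: 10 (0.5 M in THF, 1.3 equiv), THF, 0 °C; aq. NH4Cl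
Reagents that add atoms: none
Why: 1,2-Addition of an alkynyl Grignard reagent to an aldehyde that cannot enolise; the new carbinol centre is racemic and is erased in step 7.

Step 7
Reactants: 11 (±)-1-[4-methoxy-2,6-bis(methoxymethoxy)phenyl]prop-2-yn-1-ol
Product: 12 1-[4-methoxy-2,6-bis(methoxymethoxy)phenyl]prop-2-yn-1-one
Conditions: activated MnO2 (excess), CH2Cl2, rt
Reagents that add atoms: none
Why: Manganese dioxide oxidation of a benzylic–propargylic alcohol under neutral conditions, which spares the MOM acetals and the terminal alkyne and avoids the acid that would ionise this electron-rich carbinol.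

Step 8
Reactants: 5 tert-butyl 3-hydroxy-6-(triisopropylsilyloxy)benzofuran-2-carboxylate, 12 1-[4-methoxy-2,6-bis(methoxymethoxy)phenyl]prop-2-yn-1-one
Product: 16 tert-butyl 4-[4-methoxy-2,6-bis(methoxymethoxy)benzoyl]-5-hydroxy-8-(triisopropylsilyloxy)-1-benzoxepine-2-carboxylate, via sodium enolate 13 (not isolated), via allenolate 14 (not isolated), via cyclobutene alkoxide 15 (not isolated)
Conditions: NaH (1.05 equiv), dry THF, 0 °C until H2 evolution ends; 12 (1.05 equiv) in THF added over 2 h, 0 °C → rt; AcOH, 0 °C
Reagents that add atoms: none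
Why: The fully deprotonated hydroxybenzofuran 13 attacks through C10, as a soft carbon nucleophile and with loss of furan aromaticity, the unsubstituted alkyne terminus C9 of 12 (Michael addition); allenolate 14 then adds through C3 to the neighbouring ring ketone C2, and the strained alkoxide 15 breaks the old C2–C10 bond by retro-aldol fragmentation to a C10 carbanion stabilised by the ester and the new enone, which rests as the 1,3-diketone enolate until the acid quench. The closest known reaction type is the two-carbon ring expansion of cyclic β-keto esters with acetylenic esters and ketones, together with the related enamine–alkyne cyclobutene route from 3-amino benzo-fused five-membered heterocycles to their seven-membered homologues. Only the transient cyclobutene is closed directly (4-exo-trig aldol); the oxepine arises by scission of the fusion bond of the bicyclo[3.2.0] alkoxide, so no end-to-end seven-membered cyclisation is needed. No stereocentre is created for the product: the centres of 14 and 15 are racemic and are erased, and C10 leaves the step sp2. The step needs regiocontrol, C- over O-attack and closure over protonation: ynone polarity puts C9 on C10 and C3 on C2, O-adducts can revert by addition–elimination whereas the C-pathway ends in an irreversible fragmentation, and stoichiometric NaH, dry THF and slow addition of 12 leave the alkyne C–H as the only proton source and keep it dilute. The bulky tert-butyl ester keeps the allenolate off the ester carbonyl, so the ketone is the only acceptor within reach.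

Step 9
Reactants: 16 tert-butyl 4-[4-methoxy-2,6-bis(methoxymethoxy)benzoyl]-5-hydroxy-8-(triisopropylsilyloxy)-1-benzoxepine-2-carboxylate
Product: 19 C9=C10-unsaturated oxepinoflavone acid (5-hydroxy-7-methoxy-4'-(triisopropylsilyloxy)flavone bridged from C3 through C9H=C10(CO2H) to the 2'-oxygen), via bisphenol diketone 17 (not isolated), via chromone tert-butyl ester 18 (not isolated)
Conditions: TFA–CH2Cl2 (1:2), H2O (5 equiv), 0 °C → rt
Reagents that add atoms: none
Why: Acidolysis of the two aryl MOM acetals frees bisphenol 17, either of whose equivalent hydroxyls adds to the C2 carbonyl of the 1,3-diketone and loses water (the cyclodehydration that ends a Baker–Venkataraman flavone synthesis), and the same acid removes the tert-butyl group as isobutene, so hydroxide never meets the acid-stable aryl silyl ether or the pyranone.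

Step 10
Reactants: 19 C9=C10-unsaturated oxepinoflavone acid
Product: 20 (10R)-9,10-dihydro oxepinoflavone acid (C3–C9H2–C10H(CO2H)–O–C2')
Conditions: [Ir(cod)(DTB-Bn-SIPHOX)]BArF (1 mol %, the enantiomer that delivers the (10R) acid), H2 (6 atm), Et3N (1 equiv), MeOH, 40 °C; dilute acid work-up
Reagents that add atoms: none
Why: Carboxylate-directed iridium-catalysed asymmetric hydrogenation of a (Z)-configured α-aryloxy-β-aryl acrylic acid, an established substrate class for spiro phosphine–oxazoline iridium catalysts: the carboxylate binds the metal, the ligand pocket admits hydrogen only to the Si face of C10 (priorities O > CO2H > C9), which gives (R), and the tetrasubstituted C2=C3 bond of the pyranone is not reduced.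

Step 11
Reactants: 20 (10R)-9,10-dihydro oxepinoflavone acid
Product: 21 (10R)-methyl ester of 20
Conditions: TMSCHN2 (1.2 equiv), toluene–MeOH (4:1), 0 °C
Reagents that add atoms: (trimethylsilyl)diazomethane, C[Si](C)(C)C=[N+]=[N-]
Why: O-Methylation of the carboxylic acid by (trimethylsilyl)diazomethane under neutral conditions, so the C10 centre next to the carbonyl is not exposed to base and the chelated 5-OH, far less acidic than the acid, stays free.

Step 12
Reactants: 21 (10R)-methyl ester
Product: 22 (10R)-10-(2-hydroxypropan-2-yl) oxepinoflavone, 4'-O-TIPS, C6 unsubstituted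
Conditions: MeMgBr (5 equiv), THF, −40 → 0 °C; aq. NH4Cl
Reagents that add atoms: methylmagnesium bromide, C[Mg]Br
Why: Double Grignard addition to an ester: the first equivalent turns 5-OH into a magnesium phenoxide chelated to C4=O, which makes the pyranone carbonyl an electron-rich vinylogous carboxylate shielded by C9 and the peri oxygen, whereas the α-aryloxy ester is activated by chelation, and addition at low temperature should outrun enolisation, so C10 keeps its configuration.

Step 13
Reactants: 22 (10R)-tertiary alcohol
Product: 23 (10R)-6-iodo derivative of 22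
Conditions: BnMe3N·ICl2 (1.05 equiv), CaCO3, CH2Cl2–MeOH (5:2), rt
Reagents that add atoms: benzyltrimethylammonium dichloroiodate, C[N+](C)(C)Cc1ccccc1.Cl[I-]Cl
Why: Electrophilic aromatic iodination with a dichloroiodate salt, a reagent known to attack C6 of flavones that carry a free 5-OH and an alkylated 7-oxygen (ortho to the phenol), while ring B is deactivated by conjugation with the pyranone and its open positions are screened by the bulky silyl ether.

Step 14
Reactants: 24 3-methylbut-1-yne
Product: 25 (E)-4,4,5,5-tetramethyl-2-(3-methylbut-1-enyl)-1,3,2-dioxaborolane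
Conditions: pinacolborane (1.0 equiv), Cy2BH (5 mol %), neat, sealed vessel, rt
Reagents that add atoms: pinacolborane, [H]B1OC(C)(C)C(C)(C)O1
Why: Borane-catalysed hydroboration of a terminal alkyne with pinacolborane: syn addition with boron at the unhindered terminus fixes the E geometry.

Step 15
Reactants: 23 (10R)-6-iodide, 25 (E)-alkenylboronate
Product: 26 4'-O-TIPS ether of the target
Conditions: Pd(dppf)Cl2·CH2Cl2 (5 mol %), K2CO3 (3 equiv), 1,4-dioxane–H2O (5:1), 80 °C
Reagents that add atoms: none
Why: Suzuki–Miyaura coupling of an aryl iodide with an alkenylboronate, which proceeds with retention of the E geometry and is established for iodoflavones with a free 5-OH; partial loss of the silyl group under the aqueous base would do no harm because it is removed next.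

Step 16
Reactants: 26 4'-O-TIPS ether of the target
Product: 27 CNP0216454.1
Conditions: TBAF (1.1 equiv), AcOH (1.1 equiv), THF, 0 °C
Reagents that add atoms: none
Why: Fluoride cleavage of the aryl silyl ether, buffered with acetic acid so that the medium stays non-basic; the alkene, the tertiary alcohol and C10 are inert to it.

**Compound list**

1 | methyl 2,4-dihydroxybenzoate | COC(=O)c1ccc(O)cc1O | starting material
2 | methyl 2-hydroxy-4-(triisopropylsilyloxy)benzoate | COC(=O)c1ccc(O[Si](C(C)C)(C(C)C)C(C)C)cc1O | intermediate
3 | tert-butyl bromoacetate | CC(C)(C)OC(=O)CBr | starting material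
4 | methyl 2-(2-tert-butoxy-2-oxoethoxy)-4-(triisopropylsilyloxy)benzoate | COC(=O)c1ccc(O[Si](C(C)C)(C(C)C)C(C)C)cc1OCC(=O)OC(C)(C)C | intermediate
5 | tert-butyl 3-hydroxy-6-(triisopropylsilyloxy)benzofuran-2-carboxylate | CC(C)(C)OC(=O)c1oc2cc(O[Si](C(C)C)(C(C)C)C(C)C)ccc2c1O | intermediate
6 | 5-methoxyresorcinol | COc1cc(O)cc(O)c1 | starting material
7 | 1-methoxy-3,5-bis(methoxymethoxy)benzene | COCOc1cc(OC)cc(OCOC)c1 | intermediate
8 | [4-methoxy-2,6-bis(methoxymethoxy)phenyl]lithium | [Li]c1c(OCOC)cc(OC)cc1OCOC | intermediate
9 | 4-methoxy-2,6-bis(methoxymethoxy)benzaldehyde | O=Cc1c(OCOC)cc(OC)cc1OCOC | intermediate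
10 | ethynylmagnesium bromide | C#C[Mg]Br | starting material
11 | (±)-1-[4-methoxy-2,6-bis(methoxymethoxy)phenyl]prop-2-yn-1-ol | C#CC(O)c1c(OCOC)cc(OC)cc1OCOC | intermediate
12 | 1-[4-methoxy-2,6-bis(methoxymethoxy)phenyl]prop-2-yn-1-one | C#CC(=O)c1c(OCOC)cc(OC)cc1OCOC | intermediate
13 | sodium enolate of 5 | CC(C)(C)OC(=O)c1oc2cc(O[Si](C(C)C)(C(C)C)C(C)C)ccc2c1[O-].[Na+] | intermediate
14 | sodium allenolate, racemic C2-(3-aryl-3-oxidopropadienyl)benzofuran-3-one-2-carboxylate | CC(C)(C)OC(=O)C1(C=C=C([O-])c2c(OCOC)cc(OC)cc2OCOC)Oc2cc(O[Si](C(C)C)(C(C)C)C(C)C)ccc2C1=O.[Na+] | intermediate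
15 | sodium alkoxide of the racemic cyclobuta[b]benzofuran (cyclobutene fused across the old C2–C10 bond) | CC(C)(C)OC(=O)C12C=C(C(=O)c3c(OCOC)cc(OC)cc3OCOC)C1([O-])c1ccc(O[Si](C(C)C)(C(C)C)C(C)C)cc1O2.[Na+] | intermediate
16 | tert-butyl 4-[4-methoxy-2,6-bis(methoxymethoxy)benzoyl]-5-hydroxy-8-(triisopropylsilyloxy)-1-benzoxepine-2-carboxylate | CC(C)(C)OC(=O)C1=CC(C(=O)c2c(OCOC)cc(OC)cc2OCOC)=C(O)c2ccc(O[Si](C(C)C)(C(C)C)C(C)C)cc2O1 | intermediate
17 | tert-butyl 4-(2,6-dihydroxy-4-methoxybenzoyl)-5-hydroxy-8-(triisopropylsilyloxy)-1-benzoxepine-2-carboxylate | CC(C)(C)OC(=O)C1=CC(C(=O)c2c(O)cc(OC)cc2O)=C(O)c2ccc(O[Si](C(C)C)(C(C)C)C(C)C)cc2O1 | intermediate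
18 | tert-butyl ester of 19 | CC(C)(C)OC(=O)C1=Cc2c(oc3cc(OC)cc(O)c3c2=O)-c2ccc(O[Si](C(C)C)(C(C)C)C(C)C)cc2O1 | intermediate
19 | C9=C10-unsaturated oxepinoflavone acid | OC(=O)C1=Cc2c(oc3cc(OC)cc(O)c3c2=O)-c2ccc(O[Si](C(C)C)(C(C)C)C(C)C)cc2O1 | intermediate
20 | (10R)-9,10-dihydro oxepinoflavone acid | COc1cc2oc3c(c(=O)c2c(O)c1)C[C@H](C(=O)O)Oc1cc(O[Si](C(C)C)(C(C)C)C(C)C)ccc1-3 | intermediate
21 | (10R)-methyl ester | COc1cc2oc3c(c(=O)c2c(O)c1)C[C@H](C(=O)OC)Oc1cc(O[Si](C(C)C)(C(C)C)C(C)C)ccc1-3 | intermediate
22 | (10R)-10-(2-hydroxypropan-2-yl) oxepinoflavone 4'-O-TIPS ether | COc1cc2oc3c(c(=O)c2c(O)c1)C[C@H](C(C)(C)O)Oc1cc(O[Si](C(C)C)(C(C)C)C(C)C)ccc1-3 | intermediate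
23 | (10R)-6-iodide | COc1cc2oc3c(c(=O)c2c(O)c1I)C[C@H](C(C)(C)O)Oc1cc(O[Si](C(C)C)(C(C)C)C(C)C)ccc1-3 | intermediate
24 | 3-methylbut-1-yne | C#CC(C)C | starting material
25 | (E)-4,4,5,5-tetramethyl-2-(3-methylbut-1-enyl)-1,3,2-dioxaborolane | CC(C)/C=C/B1OC(C)(C)C(C)(C)O1 | intermediate
26 | 4'-O-TIPS ether of the target | COc1cc2oc3c(c(=O)c2c(O)c1/C=C/C(C)C)C[C@H](C(C)(C)O)Oc1cc(O[Si](C(C)C)(C(C)C)C(C)C)ccc1-3 | intermediate
27 | CNP0216454.1, (10R) | COc1cc2oc3c(c(=O)c2c(O)c1/C=C/C(C)C)C[C@H](C(C)(C)O)Oc1cc(O)ccc1-3 | target

**Step count**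

Total step count: 16.
Longest linear sequence: 12 steps (6 → 27 through steps 4–13, 15 and 16).

**Steps most likely to fail**

Step 8. The allenolate may be protonated (by the alkyne C–H or by adventitious water) before it closes on the ketone, which stops the cascade at the open Michael stage. O-alkenylation of the enolate may also compete.

The fallback sets out from 5 and 12 and makes the two bonds separately. The C9–C10 bond would be formed on purpose under protic, amine-catalysed conditions (Et3N 10 mol %, CH2Cl2, rt). This is a known conjugate addition of benzofuranone carboxylates to alkynones. It should give the racemic Michael adduct tert-butyl 2-{(E)-3-[4-methoxy-2,6-bis(methoxymethoxy)phenyl]-3-oxoprop-1-enyl}-3-oxo-6-(triisopropylsilyloxy)-2,3-dihydrobenzofuran-2-carboxylate F1.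

α-Iodination of the enone (I2, pyridine, CH2Cl2, rt) would give the (Z)-α-iodoenone F2, in which iodine stands cis to C10. Iodine–magnesium exchange (i-PrMgCl·LiCl, THF, −78 °C) would then regenerate the C3 carbanion in a medium without any proton source. Closure on C2, fragmentation and an AcOH quench come back to the route at 16.

Step 10. Facial selectivity may be poor or turnover slow, because the boat-shaped tetracyclic acid may not fit the ligand pocket as open-chain α-aryloxycinnamic acids do.

The fallback sets out from 19 and replaces asymmetric catalysis by resolution. Hydrogenation over Pd/C (H2 1 atm, EtOAc, rt) would give the racemic dihydro acid F3. TMSCHN2 would then give the racemic methyl ester F4. Preparative chromatography on a chiral stationary phase (SFC) would deliver the (R)-ester, which comes back to the route at 21. The unwanted (S)-methyl ester F5 could be re-equilibrated to F4 with DBU and separated again.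

Step 12. The hard methyl nucleophile may attack the pyranone (C4 or C2) in competition with the ester, or enolisation at C10 may erode the configuration.

The fallback sets out from 20 and uses only zinc and titanium methyl reagents, which leave chromones alone. EtSH, EDC and HOBt (CH2Cl2, 0 °C) would give the (10R)-S-ethyl thioester F6. Fukuyama coupling (MeZnI, PdCl2(PPh3)2, toluene, rt) would give the (10R)-methyl ketone F7. MeTi(OiPr)3 (CH2Cl2, −20 °C → rt), a ketone-selective methyl donor, would add to F7 and come back to the route at 22.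

**Further compounds**

F1 | step 8 | racemic tert-butyl 2-{(E)-3-[4-methoxy-2,6-bis(methoxymethoxy)phenyl]-3-oxoprop-1-enyl}-3-oxo-6-(triisopropylsilyloxy)-2,3-dihydrobenzofuran-2-carboxylate | CC(C)(C)OC(=O)C1(/C=C/C(=O)c2c(OCOC)cc(OC)cc2OCOC)Oc2cc(O[Si](C(C)C)(C(C)C)C(C)C)ccc2C1=O
F2 | step 8 | racemic (Z)-α-iodoenone derived from F1 | CC(C)(C)OC(=O)C1(/C=C(\I)C(=O)c2c(OCOC)cc(OC)cc2OCOC)Oc2cc(O[Si](C(C)C)(C(C)C)C(C)C)ccc2C1=O
F3 | step 10 | racemic 9,10-dihydro oxepinoflavone acid | COc1cc2oc3c(c(=O)c2c(O)c1)CC(C(=O)O)Oc1cc(O[Si](C(C)C)(C(C)C)C(C)C)ccc1-3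
F4 | step 10 | racemic methyl ester | COc1cc2oc3c(c(=O)c2c(O)c1)CC(C(=O)OC)Oc1cc(O[Si](C(C)C)(C(C)C)C(C)C)ccc1-3
F5 | step 10 | (10S)-methyl ester | COc1cc2oc3c(c(=O)c2c(O)c1)C[C@@H](C(=O)OC)Oc1cc(O[Si](C(C)C)(C(C)C)C(C)C)ccc1-3
F6 | step 12 | (10R)-S-ethyl thioester | COc1cc2oc3c(c(=O)c2c(O)c1)C[C@H](C(=O)SCC)Oc1cc(O[Si](C(C)C)(C(C)C)C(C)C)ccc1-3
F7 | step 12 | (10R)-methyl ketone | COc1cc2oc3c(c(=O)c2c(O)c1)C[C@H](C(C)=O)Oc1cc(O[Si](C(C)C)(C(C)C)C(C)C)ccc1-3
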